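**Retrosynthetic overview**
1. Target ⇐ hydrogenolysis of five benzyl ethers ⇐ sulfation of the single free 7''-OH ⇐ MOM removal from the fully assembled, protected flavanone–flavone 23.
2. Key disconnection (ring C of the flavanone, closed last): 23 ⇒ β-hydroxy ester 14 (the O1–C2–C3–C4 unit, with ring B on C2 and the complete flavone on C3) + 3,5-bis(benzyloxy)benzyne 21 (ring A). One aryne annulation makes O1–C8a and C4–C4a.
3. Enabling feature: in ring A, C8a (bearing O1) and C4a (bearing C4) are adjacent and C5, next to C4a, carries oxygen. Ring A is therefore a 3-alkoxy aryne whose polarisation sends the alkoxide to C8a and the aryl anion to C4a. C3 is α to C4=O, so it settles as the trans epimer and only C2 has to be set beforehand.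
4. 14 ⇐ Evans syn aldol (sets C2) of the (flavon-8-yl)acetyl oxazolidinone 10 with 4-(benzyloxy)benzaldehyde; 10 ⇐ apigenin by 7-O-MOM/5,4'-di-O-benzyl protection, C8 iodination and Reformatsky–Negishi coupling.
5. Ring order: the flavone rings are taken intact from apigenin; ring A of the flavanone is prepared separately as silylaryl triflate 20; ring C of the flavanone is formed in the key step.

Key step: step 12

Remark: the aryl hydrogen sulfate is drawn as the free acid and 25 and 26 are listed that way; in the flask they would be handled as sodium salts and the acid form released only at the end by cation exchange.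

Step 1
Reactants: 1 apigenin
Product: 2 5-hydroxy-2-(4-hydroxyphenyl)-7-(methoxymethoxy)-4H-chromen-4-one
Conditions: MOMCl (1.0 equiv), K2CO3 (1.0 equiv), DMF, 0 °C
Reagents that add atoms: chloromethyl methyl ether, COCCl
Why: Williamson etherification; the 7-OH is the most acidic phenol (vinylogous acid), the 5-OH is held in a hydrogen bond to C4=O and the 4'-OH is less acidic, so one equivalent of base and electrophile should alkylate O7 preferentially.

Step 2
Reactants: 2 7-O-MOM-apigenin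
Product: 3 5-(benzyloxy)-2-[4-(benzyloxy)phenyl]-7-(methoxymethoxy)-4H-chromen-4-one
Conditions: BnBr (2.5 equiv), K2CO3 (3 equiv), DMF, 70 °C
Reagents that add atoms: benzyl bromide, BrCc1ccccc1
Why: Williamson etherification; excess benzyl bromide and heating should alkylate the 4'-OH and also the chelated 5-OH, while the MOM acetal is stable to base.

Step 3
Reactants: 3 protected flavone
Product: 4 5-(benzyloxy)-2-[4-(benzyloxy)phenyl]-8-iodo-7-(methoxymethoxy)-4H-chromen-4-one
Conditions: NIS (1.1 equiv), TFA (0.1 equiv), MeCN, 0 °C → rt, dark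
Reagents that add atoms: N-iodosuccinimide, O=C1CCC(=O)N1I
Why: Electrophilic aromatic iodination; in 5,7-di-O-alkylated flavones C8 (para to O5, ortho to O7 and O1) is the most nucleophilic nuclear position, whereas C6 is flanked by the bulky 5-benzyloxy group.

Step 4
Reactants: 4 8-iodoflavone; 5 (2-ethoxy-2-oxoethyl)zinc bromide
Product: 6 ethyl 2-[5-(benzyloxy)-2-[4-(benzyloxy)phenyl]-7-(methoxymethoxy)-4-oxo-4H-chromen-8-yl]acetate
Conditions: Pd2(dba)3 (2.5 mol %), XPhos (10 mol %), THF, 60 °C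
Reagents that add atoms: none
Why: Negishi-type cross-coupling of a Reformatsky reagent (palladium-catalysed α-arylation of a zinc ester enolate); the bulky biarylphosphine supports oxidative addition of the hindered aryl iodide to zerovalent palladium and the mild zinc enolate should leave the chromone untouched.

Step 5
Reactants: 6 ethyl flavonylacetate
Product: 7 2-[5-(benzyloxy)-2-[4-(benzyloxy)phenyl]-7-(methoxymethoxy)-4-oxo-4H-chromen-8-yl]acetic acid
Conditions: LiOH (3 equiv), THF/MeOH/H2O, rt; then 1 M HCl, 0 °C, pH 3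
Reagents that add atoms: lithium hydroxide, [Li+].[OH-]
Why: Ester saponification; the chromone, benzyl ethers and MOM acetal should tolerate aqueous LiOH at room temperature and a short cold acidification.

Step 6
Reactants: 7 flavonylacetic acid; 8 (R)-4-benzyloxazolidin-2-one
Product: 10 (R)-4-benzyl-3-[2-[5-(benzyloxy)-2-[4-(benzyloxy)phenyl]-7-(methoxymethoxy)-4-oxo-4H-chromen-8-yl]acetyl]oxazolidin-2-one, via mixed pivalic anhydride 9 (not isolated)
Conditions: PivCl, Et3N, THF, −20 °C; then 8, LiCl, rt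
Reagents that add atoms: none
Why: N-acylation of the oxazolidinone through a mixed anhydride; the auxiliary should attack the less hindered arylacetyl carbonyl rather than the pivaloyl carbonyl.

Step 7
Reactants: 10 N-acyl oxazolidinone; 11 4-(benzyloxy)benzaldehyde
Product: 13 (R)-4-benzyl-3-[(2R,3R)-2-[5-(benzyloxy)-2-[4-(benzyloxy)phenyl]-7-(methoxymethoxy)-4-oxo-4H-chromen-8-yl]-3-[4-(benzyloxy)phenyl]-3-hydroxypropanoyl]oxazolidin-2-one, via Z-boron enolate 12 (not isolated)
Conditions: Bu2BOTf (2.2 equiv), i-Pr2NEt (2.5 equiv), CH2Cl2, −78 → 0 °C; 11, −78 → 0 °C; pH 7 buffer, MeOH, 30% H2O2, 0 °C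
Reagents that add atoms: none
Why: Evans syn aldol; the Z-boron enolate should react through a Zimmerman–Traxler chair on the face opposite the benzyl group of the (R)-auxiliary, which sets the carbinol carbon as R (the future C2) and the α-carbon as R (syn), the extra boron triflate covering coordination to the chromone carbonyl.

Step 8
Reactants: 13 syn-aldol adduct
Product: 14 methyl (2R,3R)-2-[5-(benzyloxy)-2-[4-(benzyloxy)phenyl]-7-(methoxymethoxy)-4-oxo-4H-chromen-8-yl]-3-[4-(benzyloxy)phenyl]-3-hydroxypropanoate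
Conditions: Sm(OTf)3 (0.3 equiv), MeOH/CH2Cl2, rt
Reagents that add atoms: methanol, CO
Why: Lewis-acid-catalysed transesterification of a β-hydroxy imide; chelation of the β-hydroxyl and the exocyclic carbonyl should activate the acyl group under non-basic conditions that avoid retro-aldol cleavage.

Step 9
Reactants: 15 3,5-bis(benzyloxy)phenol
Product: 16 3,5-bis(benzyloxy)phenyl N-isopropylcarbamate
Conditions: i-PrNCO, Et3N (cat.), CH2Cl2, rt
Reagents that add atoms: isopropyl isocyanate, CC(C)N=C=O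
Why: Base-catalysed addition of the phenol to the isocyanate (carbamoylation) installs the group that directs the ortho-metalation.

Step 10
Reactants: 16 aryl carbamate
Product: 18 3,5-bis(benzyloxy)-2-(trimethylsilyl)phenyl N-isopropylcarbamate, via N-silyl carbamate 17 (not isolated)
Conditions: TBSOTf, TMEDA, Et2O, 0 °C → rt; n-BuLi, TMEDA, −78 °C; TMSCl, −78 °C → rt; aq. NaHCO3
Reagents that add atoms: chlorotrimethylsilane, C[Si](C)(C)Cl
Why: Directed ortho-metalation; the N-silylated carbamate and the neighbouring benzyloxy group should jointly direct lithiation to C2 (C2 and C6 are equivalent), TMSCl traps the carbanion and the N-silyl group is lost on aqueous work-up.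

Step 11
Reactants: 18 ortho-silyl carbamate
Product: 20 3,5-bis(benzyloxy)-2-(trimethylsilyl)phenyl trifluoromethanesulfonate, via silylphenol 19 (not isolated)
Conditions: Et2NH, DBU, MeCN, 40 °C; then PhNTf2, rt
Reagents that add atoms: N-phenylbis(trifluoromethanesulfonimide), O=S(=O)(N(c1ccccc1)S(=O)(=O)C(F)(F)F)C(F)(F)F
Why: Base-induced E1cB cleavage of the N–H carbamate (the isocyanate is trapped by Et2NH as a urea) followed by O-triflation of the phenoxide in the same flask.

Step 12
Reactants: 14 β-hydroxy methyl ester; 20 silylaryl triflate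
Product: 23 (2R,3S)-5,7-bis(benzyloxy)-2-[4-(benzyloxy)phenyl]-3-[5-(benzyloxy)-2-[4-(benzyloxy)phenyl]-7-(methoxymethoxy)-4-oxo-4H-chromen-8-yl]chroman-4-one, via 3,5-bis(benzyloxy)benzyne 21 (not isolated), via cis-flavanone 22 (not isolated)
Conditions: CsF (4 equiv), 20 (2 equiv, added slowly), toluene/MeCN 3:1, 50 °C
Reagents that add atoms: none
Why: Proposed new method: fluoride removes the trimethylsilyl group of 20 with loss of triflate to give aryne 21, the fluoride-bound alkoxide of 14 adds to the aryne carbon remote from the neighbouring benzyloxy group (the future C8a), and the aryl anion formed at the future C4a attacks the methyl ester and expels methoxide, a net loss of methanol. The closest known reaction type is the CsF-mediated annulation of arynes with ortho-hydroxy- or ortho-amino-benzoate esters to xanthones and acridones, together with the O–H insertion of arynes into aliphatic alcohols; the new element is an aliphatic β-hydroxy ester as the O/acyl partner. Ring C closes by a 6-exo-trig acyl substitution of the aryl carbanion on the ester, a formal [4+2] annulation of the O1–C2–C3–C4 unit with the two aryne carbons. C2 keeps the R configuration from the aldol because no bond to it is made or broken, and C3, α to the new ketone, should equilibrate through the enolate from the first-formed cis isomer 22 to the diequatorial trans isomer 23. The step needs regioselective aryne addition, O- rather than C-attack and no retro-aldol: the first is secured by the 3-benzyloxy group of the aryne (distortion, and inductive stabilisation of the anion ortho to oxygen), the others by the 2,6-dioxygenated flavonyl ring on the α-carbon, which is twisted out of conjugation and keeps that C–H weakly acidic, and by the nearly neutral fluoride medium.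

Step 13
Reactants: 23 protected trans-flavanone–flavone
Product: 24 (2R,3S)-5,7-bis(benzyloxy)-2-[4-(benzyloxy)phenyl]-3-[5-(benzyloxy)-2-[4-(benzyloxy)phenyl]-7-hydroxy-4-oxo-4H-chromen-8-yl]chroman-4-one
Conditions: HCl (2 M in MeOH), THF, 40 °C
Reagents that add atoms: none
Why: Acid-catalysed acetal cleavage (transacetalisation to dimethoxymethane) frees only O7''; benzyl ethers and C2 should be stable to dilute acid, and any residual cis epimer should converge to trans through the enol.

Step 14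
Reactants: 24 7''-phenol
Product: 25 5-(benzyloxy)-2-[4-(benzyloxy)phenyl]-8-[(2R,3S)-5,7-bis(benzyloxy)-2-[4-(benzyloxy)phenyl]-4-oxochroman-3-yl]-4-oxo-4H-chromen-7-yl hydrogen sulfate
Conditions: SO3·pyridine (5 equiv), pyridine, 40 °C; aq. NaHCO3 work-up
Reagents that add atoms: sulfur trioxide–pyridine complex, [O-]S(=O)(=O)[n+]1ccccc1
Why: O-sulfation of a phenol with an amine–SO3 complex; O7'' is the only free hydroxyl, so no selectivity between phenols is required.

Step 15
Reactants: 25 pentabenzyl sulfate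
Product: 26 5-hydroxy-8-[(2R,3S)-5,7-dihydroxy-2-(4-hydroxyphenyl)-4-oxochroman-3-yl]-2-(4-hydroxyphenyl)-4-oxo-4H-chromen-7-yl hydrogen sulfate (CNP0271389.1)
Conditions: H2 (1 atm), 10% Pd/C, THF/MeOH, rt; then cation-exchange resin (H+ form), 0 °C
Reagents that add atoms: none
Why: Hydrogenolysis of benzyl aryl ethers; the aryl sulfate salt is inert to hydrogenation, and a short reaction at 1 atm should spare the chromone double bond and the benzylic C2–O1 bond of the flavanone.

**Compound list**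
1 | apigenin (5,7-dihydroxy-2-(4-hydroxyphenyl)-4H-chromen-4-one) | O=c1cc(-c2ccc(O)cc2)oc2cc(O)cc(O)c12 | starting material
2 | 5-hydroxy-2-(4-hydroxyphenyl)-7-(methoxymethoxy)-4H-chromen-4-one | COCOc1cc(O)c2c(=O)cc(-c3ccc(O)cc3)oc2c1 | intermediate
3 | 5-(benzyloxy)-2-[4-(benzyloxy)phenyl]-7-(methoxymethoxy)-4H-chromen-4-one | COCOc1cc(OCc2ccccc2)c2c(=O)cc(-c3ccc(OCc4ccccc4)cc3)oc2c1 | intermediate
4 | 5-(benzyloxy)-2-[4-(benzyloxy)phenyl]-8-iodo-7-(methoxymethoxy)-4H-chromen-4-one | COCOc1cc(OCc2ccccc2)c2c(=O)cc(-c3ccc(OCc4ccccc4)cc3)oc2c1I | intermediate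
5 | (2-ethoxy-2-oxoethyl)zinc bromide (commercial solution in THF) | CCOC(=O)C[Zn]Br | starting material
6 | ethyl 2-[5-(benzyloxy)-2-[4-(benzyloxy)phenyl]-7-(methoxymethoxy)-4-oxo-4H-chromen-8-yl]acetate | CCOC(=O)Cc1c(OCOC)cc(OCc2ccccc2)c2c(=O)cc(-c3ccc(OCc4ccccc4)cc3)oc12 | intermediate
7 | 2-[5-(benzyloxy)-2-[4-(benzyloxy)phenyl]-7-(methoxymethoxy)-4-oxo-4H-chromen-8-yl]acetic acid | OC(=O)Cc1c(OCOC)cc(OCc2ccccc2)c2c(=O)cc(-c3ccc(OCc4ccccc4)cc3)oc12 | intermediate
8 | (R)-4-benzyloxazolidin-2-one | O=C1N[C@H](Cc2ccccc2)CO1 | starting material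
9 | mixed anhydride of acid 7 with pivalic acid | CC(C)(C)C(=O)OC(=O)Cc1c(OCOC)cc(OCc2ccccc2)c2c(=O)cc(-c3ccc(OCc4ccccc4)cc3)oc12 | intermediate (not isolated)
10 | (R)-4-benzyl-3-[2-[5-(benzyloxy)-2-[4-(benzyloxy)phenyl]-7-(methoxymethoxy)-4-oxo-4H-chromen-8-yl]acetyl]oxazolidin-2-one | O=C(Cc1c(OCOC)cc(OCc2ccccc2)c2c(=O)cc(-c3ccc(OCc4ccccc4)cc3)oc12)N1C(=O)OC[C@H]1Cc1ccccc1 | intermediate
11 | 4-(benzyloxy)benzaldehyde | O=Cc1ccc(OCc2ccccc2)cc1 | starting material
12 | (Z)-dibutylboron enolate of imide 10 | CCCCB(CCCC)O/C(=C\c1c(OCOC)cc(OCc2ccccc2)c2c(=O)cc(-c3ccc(OCc4ccccc4)cc3)oc12)N1C(=O)OC[C@H]1Cc1ccccc1 | intermediate (not isolated)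
13 | (R)-4-benzyl-3-[(2R,3R)-2-[5-(benzyloxy)-2-[4-(benzyloxy)phenyl]-7-(methoxymethoxy)-4-oxo-4H-chromen-8-yl]-3-[4-(benzyloxy)phenyl]-3-hydroxypropanoyl]oxazolidin-2-one | O=C([C@H](c1c(OCOC)cc(OCc2ccccc2)c2c(=O)cc(-c3ccc(OCc4ccccc4)cc3)oc12)[C@@H](O)c1ccc(OCc2ccccc2)cc1)N1C(=O)OC[C@H]1Cc1ccccc1 | intermediate
14 | methyl (2R,3R)-2-[5-(benzyloxy)-2-[4-(benzyloxy)phenyl]-7-(methoxymethoxy)-4-oxo-4H-chromen-8-yl]-3-[4-(benzyloxy)phenyl]-3-hydroxypropanoate | COC(=O)[C@H](c1c(OCOC)cc(OCc2ccccc2)c2c(=O)cc(-c3ccc(OCc4ccccc4)cc3)oc12)[C@@H](O)c1ccc(OCc2ccccc2)cc1 | intermediate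
15 | 3,5-bis(benzyloxy)phenol | Oc1cc(OCc2ccccc2)cc(OCc2ccccc2)c1 | starting material
16 | 3,5-bis(benzyloxy)phenyl N-isopropylcarbamate | CC(C)NC(=O)Oc1cc(OCc2ccccc2)cc(OCc2ccccc2)c1 | intermediate
17 | 3,5-bis(benzyloxy)phenyl N-(tert-butyldimethylsilyl)-N-isopropylcarbamate | CC(C)N([Si](C)(C)C(C)(C)C)C(=O)Oc1cc(OCc2ccccc2)cc(OCc2ccccc2)c1 | intermediate (not isolated)
18 | 3,5-bis(benzyloxy)-2-(trimethylsilyl)phenyl N-isopropylcarbamate | CC(C)NC(=O)Oc1cc(OCc2ccccc2)cc(OCc2ccccc2)c1[Si](C)(C)C | intermediate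
19 | 3,5-bis(benzyloxy)-2-(trimethylsilyl)phenol | Oc1cc(OCc2ccccc2)cc(OCc2ccccc2)c1[Si](C)(C)C | intermediate (not isolated)
20 | 3,5-bis(benzyloxy)-2-(trimethylsilyl)phenyl trifluoromethanesulfonate | O=S(=O)(Oc1cc(OCc2ccccc2)cc(OCc2ccccc2)c1[Si](C)(C)C)C(F)(F)F | intermediate
21 | 3,5-bis(benzyloxy)benzyne (1,2-didehydro-3,5-bis(benzyloxy)benzene) | C1#CC(OCc2ccccc2)=CC(OCc2ccccc2)=C1 | intermediate (not isolated)
22 | (2R,3R)-5,7-bis(benzyloxy)-2-[4-(benzyloxy)phenyl]-3-[5-(benzyloxy)-2-[4-(benzyloxy)phenyl]-7-(methoxymethoxy)-4-oxo-4H-chromen-8-yl]chroman-4-one (2,3-cis) | O=C1c2c(OCc3ccccc3)cc(OCc3ccccc3)cc2O[C@@H](c2ccc(OCc3ccccc3)cc2)[C@H]1c1c(OCOC)cc(OCc2ccccc2)c2c(=O)cc(-c3ccc(OCc4ccccc4)cc3)oc12 | intermediate (not isolated)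
23 | (2R,3S)-5,7-bis(benzyloxy)-2-[4-(benzyloxy)phenyl]-3-[5-(benzyloxy)-2-[4-(benzyloxy)phenyl]-7-(methoxymethoxy)-4-oxo-4H-chromen-8-yl]chroman-4-one (2,3-trans) | O=C1c2c(OCc3ccccc3)cc(OCc3ccccc3)cc2O[C@@H](c2ccc(OCc3ccccc3)cc2)[C@@H]1c1c(OCOC)cc(OCc2ccccc2)c2c(=O)cc(-c3ccc(OCc4ccccc4)cc3)oc12 | intermediate
24 | (2R,3S)-5,7-bis(benzyloxy)-2-[4-(benzyloxy)phenyl]-3-[5-(benzyloxy)-2-[4-(benzyloxy)phenyl]-7-hydroxy-4-oxo-4H-chromen-8-yl]chroman-4-one | O=C1c2c(OCc3ccccc3)cc(OCc3ccccc3)cc2O[C@@H](c2ccc(OCc3ccccc3)cc2)[C@@H]1c1c(O)cc(OCc2ccccc2)c2c(=O)cc(-c3ccc(OCc4ccccc4)cc3)oc12 | intermediate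
25 | 5-(benzyloxy)-2-[4-(benzyloxy)phenyl]-8-[(2R,3S)-5,7-bis(benzyloxy)-2-[4-(benzyloxy)phenyl]-4-oxochroman-3-yl]-4-oxo-4H-chromen-7-yl hydrogen sulfate | O=C1c2c(OCc3ccccc3)cc(OCc3ccccc3)cc2O[C@@H](c2ccc(OCc3ccccc3)cc2)[C@@H]1c1c(OS(=O)(=O)O)cc(OCc2ccccc2)c2c(=O)cc(-c3ccc(OCc4ccccc4)cc3)oc12 | intermediate
26 | 5-hydroxy-8-[(2R,3S)-5,7-dihydroxy-2-(4-hydroxyphenyl)-4-oxochroman-3-yl]-2-(4-hydroxyphenyl)-4-oxo-4H-chromen-7-yl hydrogen sulfate (CNP0271389.1) | O=C1c2c(O)cc(O)cc2O[C@@H](c2ccc(O)cc2)[C@@H]1c1c(OS(=O)(=O)O)cc(O)c2c(=O)cc(-c3ccc(O)cc3)oc12 | target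

**Step count**
Total: 15 steps. Longest linear sequence: 12 steps (steps 1–8 and 12–15); steps 9–11 prepare the aryne precursor 20.

**Steps most likely to fail**

1. Step 12 (proposed new method). What may go wrong:
- protonation of the aryl anion before it reaches the ester, which leaves only the aryl ether;
- retro-aldol fragmentation, dehydration or C-arylation of 14 in the fluoride medium;
- erosion of the C2 configuration by base-induced opening of ring C during the C3 equilibration.

The fallback uses known chemistry and separates the two bond formations. It sets out from 14 and 20. O–H insertion of the aryne into the alcohol under conditions known for aliphatic alcohols (KF, 18-crown-6, THF, −20 °C) should give the aryl ether ester F1 with the carbinol centre untouched. Saponification (LiOH, THF/H2O, rt) should give the aryl ether acid F2. Intramolecular Friedel–Crafts acylation of the phloroglucinol ring ortho to the ether oxygen (trifluoroacetic anhydride, 2,6-di-tert-butylpyridine, CH2Cl2, 0 °C), followed by equilibration at C3 (Et3N, CH2Cl2, rt), comes back to the route at 23.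

2. Step 8. What may go wrong: attack of methanol at the ring carbonyl of the oxazolidinone instead of the hindered exocyclic acyl group, retro-aldol cleavage, or loss of the MOM acetal under Lewis acid.

The fallback sets out from 13. Hydroperoxide-mediated hydrolysis (LiOH, H2O2, THF/H2O, 0 °C), which is selective for the exocyclic carbonyl, should give the β-hydroxy acid F3. O-Methylation with trimethylsilyldiazomethane (toluene/MeOH, 0 °C) comes back to the route at 14.

3. Step 15. What may go wrong: over-reduction of the chromone C2''=C3'' double bond, hydrogenolytic opening of the benzylic C2–O1 bond of the flavanone, or hydrolysis of the sulfate if the medium turns acidic.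

The fallback avoids hydrogenation while a free sulfate is present and sets out from 24. Sulfation with 2,2,2-trichloroethyl chlorosulfate (Et3N, DMAP, THF, rt) should give the neutral trichloroethyl sulfate diester F4. Non-reductive debenzylation (BCl3, pentamethylbenzene, CH2Cl2, −78 °C) should give the pentaphenol diester F5. Reductive removal of the trichloroethyl group (Zn, HCO2NH4, MeOH, rt) comes back to the route at 26.

**Further compounds**
F1 | step 12 | methyl (2R,3R)-3-[3,5-bis(benzyloxy)phenoxy]-2-[5-(benzyloxy)-2-[4-(benzyloxy)phenyl]-7-(methoxymethoxy)-4-oxo-4H-chromen-8-yl]-3-[4-(benzyloxy)phenyl]propanoate | COC(=O)[C@H](c1c(OCOC)cc(OCc2ccccc2)c2c(=O)cc(-c3ccc(OCc4ccccc4)cc3)oc12)[C@@H](Oc1cc(OCc2ccccc2)cc(OCc2ccccc2)c1)c1ccc(OCc2ccccc2)cc1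
F2 | step 12 | (2R,3R)-3-[3,5-bis(benzyloxy)phenoxy]-2-[5-(benzyloxy)-2-[4-(benzyloxy)phenyl]-7-(methoxymethoxy)-4-oxo-4H-chromen-8-yl]-3-[4-(benzyloxy)phenyl]propanoic acid | OC(=O)[C@H](c1c(OCOC)cc(OCc2ccccc2)c2c(=O)cc(-c3ccc(OCc4ccccc4)cc3)oc12)[C@@H](Oc1cc(OCc2ccccc2)cc(OCc2ccccc2)c1)c1ccc(OCc2ccccc2)cc1
F3 | step 8 | (2R,3R)-2-[5-(benzyloxy)-2-[4-(benzyloxy)phenyl]-7-(methoxymethoxy)-4-oxo-4H-chromen-8-yl]-3-[4-(benzyloxy)phenyl]-3-hydroxypropanoic acid | OC(=O)[C@H](c1c(OCOC)cc(OCc2ccccc2)c2c(=O)cc(-c3ccc(OCc4ccccc4)cc3)oc12)[C@@H](O)c1ccc(OCc2ccccc2)cc1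
F4 | step 15 | 5-(benzyloxy)-2-[4-(benzyloxy)phenyl]-8-[(2R,3S)-5,7-bis(benzyloxy)-2-[4-(benzyloxy)phenyl]-4-oxochroman-3-yl]-4-oxo-4H-chromen-7-yl 2,2,2-trichloroethyl sulfate | O=C1c2c(OCc3ccccc3)cc(OCc3ccccc3)cc2O[C@@H](c2ccc(OCc3ccccc3)cc2)[C@@H]1c1c(OS(=O)(=O)OCC(Cl)(Cl)Cl)cc(OCc2ccccc2)c2c(=O)cc(-c3ccc(OCc4ccccc4)cc3)oc12
F5 | step 15 | 5-hydroxy-8-[(2R,3S)-5,7-dihydroxy-2-(4-hydroxyphenyl)-4-oxochroman-3-yl]-2-(4-hydroxyphenyl)-4-oxo-4H-chromen-7-yl 2,2,2-trichloroethyl sulfate | O=C1c2c(O)cc(O)cc2O[C@@H](c2ccc(O)cc2)[C@@H]1c1c(OS(=O)(=O)OCC(Cl)(Cl)Cl)cc(O)c2c(=O)cc(-c3ccc(O)cc3)oc12
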